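The route rests on disconnecting the C-4–C-5 bond of ring A (cyclohexane C-1–C-5/C-10; ring B = C-5–C-10). The key step is a 6-exo-trig reductive Heck cyclization: the C-5 enol triflate of a fully substituted ring-B ketone carbopalladates a pendant isopropenyl group, and formate reduces the neopentyl palladium species. One operation closes ring A, creates the quaternary C-4, turns the alkene CH2 into the second geminal methyl and leaves the C-5=C-6 alkene in place. It exploits the fact that the gem-dimethyl carbon C-4 sits directly on the vinylic carbon C-5. The precursor is a monocyclic cyclohexenyl triflate carrying the arene, the three stereocentres and a 4-methylpent-4-enyl chain at C-10.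

Key step: step 9

Remark on the chemistry: the (S,R,R) phosphoramidite ligand of step 3 is assumed to deliver the (3S) configuration; if the opposite sense is found, its enantiomer is used. Locants C-1 to C-10 are those of the bicyclic terpenoid part defined above.

Step 1
Reactants: 1 1,2,4,5-tetramethoxybenzene
Product: 3 (2,3,5,6-tetramethoxyphenyl)methanol, via aryllithium 2 (not isolated)
Conditions: n-BuLi, TMEDA, THF, 0 °C; then (CH2O)n, −78 °C to rt
Reagents that add atoms: paraformaldehyde as formaldehyde, C=O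
Why: Directed ortho-metalation removes the proton flanked by two methoxy groups, and the aryllithium adds to formaldehyde (hydroxymethylation).

Step 2
Reactants: 3 (2,3,5,6-tetramethoxyphenyl)methanol
Product: 4 3-(bromomethyl)-1,2,4,5-tetramethoxybenzene
Conditions: PBr3, Et2O, 0 °C
Reagents that add atoms: phosphorus tribromide, BrP(Br)Br
Why: Bromination of an electron-rich benzylic alcohol through its phosphite ester is fast at 0 °C; the bromide is used at once.

Step 3
Reactants: 5 2-methylcyclohex-2-en-1-one; 4 3-(bromomethyl)-1,2,4,5-tetramethoxybenzene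
Product: 8 (2R,3S)-2,3-dimethyl-2-(2,3,5,6-tetramethoxybenzyl)cyclohexan-1-one, via aluminium enolate 6 (not isolated), via lithium aluminate enolate 7 (not isolated)
Conditions: Me3Al, CuTC (C5H3CuO2S, copper thiophene-2-carboxylate, 2 mol %), (S)-(1,1'-binaphthalene-2,2'-diyl) N,N-bis[(R)-1-phenylethyl]phosphoramidite (4 mol %), Et2O, −30 °C; then MeLi, THF/HMPA, −30 °C; then 4, to 0 °C
Reagents that add atoms: trimethylaluminium, C[Al](C)C
Why: Copper-catalysed asymmetric conjugate addition sets C-8 under ligand control, and the regiodefined enolate should be benzylated anti to the new vicinal methyl group, which sets quaternary C-9 with its methyl cis to the C-8 methyl (tandem conjugate addition–enolate alkylation).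

Step 4
Reactants: 8 (2R,3S)-2,3-dimethyl-2-(2,3,5,6-tetramethoxybenzyl)cyclohexan-1-one
Product: 9 3-{[(1R,6S)-1,6-dimethyl-2-methylidenecyclohexyl]methyl}-1,2,4,5-tetramethoxybenzene
Conditions: Ph3PCH3Br, KOtBu, toluene, 90 °C
Reagents that add atoms: methyltriphenylphosphonium bromide, C[P+](c1ccccc1)(c1ccccc1)c1ccccc1.[Br-]
Why: Wittig methylenation with the salt-free ylide at elevated temperature is the standard answer to a ketone next to a quaternary carbon; no stereocentre is alpha to an acidic position, so none can epimerise.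

Step 5
Reactants: 9 3-{[(1R,6S)-1,6-dimethyl-2-methylidenecyclohexyl]methyl}-1,2,4,5-tetramethoxybenzene
Product: 10 (3R,4S)-3,4-dimethyl-2-methylidene-3-(2,3,5,6-tetramethoxybenzyl)cyclohexan-1-ol
Conditions: SeO2 (0.5 equiv), t-BuOOH, CH2Cl2, rt
Reagents that add atoms: tert-butyl hydroperoxide, CC(C)(C)OO; selenium dioxide, O=[Se]=O
Why: Riley allylic oxidation (ene reaction, then 2,3-sigmatropic shift) can only strike the ring CH2 at C-5, because the other allylic position C-9 is quaternary; the carbinol configuration is irrelevant.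

Step 6
Reactants: 10 (3R,4S)-3,4-dimethyl-2-methylidene-3-(2,3,5,6-tetramethoxybenzyl)cyclohexan-1-ol
Product: 11 (3R,4S)-3,4-dimethyl-2-methylidene-3-(2,3,5,6-tetramethoxybenzyl)cyclohexan-1-one
Conditions: Dess–Martin periodinane, NaHCO3, CH2Cl2, 0 °C to rt
Reagents that add atoms: none
Why: Dess–Martin oxidation of the allylic alcohol gives the alpha-methylene ketone under neutral conditions; the enone is used directly because such acceptors dimerise on standing.

Step 7
Reactants: 11 (3R,4S)-3,4-dimethyl-2-methylidene-3-(2,3,5,6-tetramethoxybenzyl)cyclohexan-1-one; 12 4-bromo-2-methylbut-1-ene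
Product: 15 (2S,3R,4S)-3,4-dimethyl-2-(4-methylpent-4-en-1-yl)-3-(2,3,5,6-tetramethoxybenzyl)cyclohexan-1-one, via Grignard reagent 13 (not isolated), via silyl enol ether 14 (not isolated)
Conditions: 12, Mg, THF; CuBr·SMe2 (10 mol %), Me3SiCl, THF, −78 °C, then 11; then NaOMe (cat.), MeOH, rt
Reagents that add atoms: none
Why: Copper-catalysed, silyl-chloride-accelerated 1,4-addition of the homoallylic Grignard reagent to the exocyclic enone joins C-1 to C-2, and methanolysis under equilibrating conditions should place the C-10 chain equatorial (cis to the C-9 methyl) in the chair that keeps the benzyl and C-8 methyl groups equatorial; any C-10 epimer is separated and re-equilibrated.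

Step 8
Reactants: 15 (2S,3R,4S)-3,4-dimethyl-2-(4-methylpent-4-en-1-yl)-3-(2,3,5,6-tetramethoxybenzyl)cyclohexan-1-one
Product: 17 (4S,5R,6S)-4,5-dimethyl-6-(4-methylpent-4-en-1-yl)-5-(2,3,5,6-tetramethoxybenzyl)cyclohex-1-en-1-yl trifluoromethanesulfonate, via potassium enolate 16 (not isolated)
Conditions: KN(SiMe3)2, THF, −78 °C; then PhNTf2, −78 to 0 °C
Reagents that add atoms: N-phenylbis(trifluoromethanesulfonimide), O=S(=O)(N(c1ccccc1)S(=O)(=O)C(F)(F)F)C(F)(F)F
Why: Kinetic deprotonation takes the unhindered C-6 methylene and not the C-10 methine beside quaternary C-9, so O-triflation gives the C-5=C-6 enol triflate and leaves C-10 untouched.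

Step 9
Reactants: 17 (4S,5R,6S)-4,5-dimethyl-6-(4-methylpent-4-en-1-yl)-5-(2,3,5,6-tetramethoxybenzyl)cyclohex-1-en-1-yl trifluoromethanesulfonate
Product: 19 3-{[(1R,2S,8aS)-1,2,5,5-tetramethyl-1,2,3,5,6,7,8,8a-octahydronaphthalen-1-yl]methyl}-1,2,4,5-tetramethoxybenzene, via alkylpalladium formate 18 (not isolated)
Conditions: Pd(OAc)2 (10 mol %), PPh3 (20 mol %), HCO2Na, Et4NCl, DMF, 80 °C
Reagents that add atoms: none
Why: Zerovalent palladium formed in situ inserts into the C-5–OTf bond, the alkenylpalladium adds syn across the 1,1-disubstituted alkene with C-5 bonding to the internal carbon C-4, and the resulting neopentyl-type alkylpalladium, which has no beta-hydrogen, takes up formate, loses CO2 and reductively eliminates C–H (reductive Mizoroki–Heck cyclization, cyclization–hydride capture). Ring A is closed in the 6-exo-trig mode, which a three-carbon tether strongly prefers over 7-endo. No new stereocentre is formed because C-4 ends with two identical methyl groups; C-8, C-9 and C-10 are spectators, and the equatorial C-10 chain lies beside the alkenylpalladium. The step needs carbopalladation to outrun direct formate reduction of the alkenylpalladium and 3-exo attack of the alkylpalladium on the C-5=C-6 alkene. Sparingly soluble sodium formate should keep the hydride concentration low during insertion, and hydride capture of the beta-hydrogen-free alkylpalladium then closes the cycle. The arene has no free position within reach of the metal, and the C-5=C-6 alkene stays where the triflate placed it.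

Step 10
Reactants: 19 3-{[(1R,2S,8aS)-1,2,5,5-tetramethyl-1,2,3,5,6,7,8,8a-octahydronaphthalen-1-yl]methyl}-1,2,4,5-tetramethoxybenzene
Product: 20 2,5-dimethoxy-3-{[(1R,2S,8aS)-1,2,5,5-tetramethyl-1,2,3,5,6,7,8,8a-octahydronaphthalen-1-yl]methyl}cyclohexa-2,5-diene-1,4-dione
Conditions: (NH4)2Ce(NO3)6, MeCN/H2O, 0 °C
Reagents that add atoms: water, O
Why: Oxidative demethylation of a para-dimethoxy pair gives the quinone (both para pairs lead to the same 2,5-dimethoxyquinone), and the hindered trisubstituted alkene should survive brief exposure at 0 °C.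

Step 11
Reactants: 20 2,5-dimethoxy-3-{[(1R,2S,8aS)-1,2,5,5-tetramethyl-1,2,3,5,6,7,8,8a-octahydronaphthalen-1-yl]methyl}cyclohexa-2,5-diene-1,4-dione
Product: 21 2-hydroxy-5-methoxy-3-{[(1R,2S,8aS)-1,2,5,5-tetramethyl-1,2,3,5,6,7,8,8a-octahydronaphthalen-1-yl]methyl}cyclohexa-2,5-diene-1,4-dione
Conditions: KOH, MeOH/H2O, rt; then aq. HCl
Reagents that add atoms: potassium hydroxide, [K+].[OH-]
Why: Addition–elimination of hydroxide (vinylogous ester saponification) should take the methoxy group next to the alkyl substituent, which is twisted out of conjugation by its two neighbours, and the vinylogous acid anion formed resists a second attack.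

Step 12
Reactants: 21 2-hydroxy-5-methoxy-3-{[(1R,2S,8aS)-1,2,5,5-tetramethyl-1,2,3,5,6,7,8,8a-octahydronaphthalen-1-yl]methyl}cyclohexa-2,5-diene-1,4-dione; 22 (S)-2-methylbutan-1-amine
Product: 23 nakijiquinone J
Conditions: NaHCO3, EtOH, rt to 40 °C
Reagents that add atoms: none
Why: Addition–elimination of the primary amine at the remaining methoxy-bearing carbon, which is unhindered beside the ring C–H, turns the vinylogous ester into the vinylogous amide without touching the amine stereocentre.

Compound list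
1 | 1,2,4,5-tetramethoxybenzene | COc1cc(OC)c(OC)cc1OC | starting material
2 | (2,3,5,6-tetramethoxyphenyl)lithium | COc1cc(OC)c(OC)c([Li])c1OC | intermediate
3 | (2,3,5,6-tetramethoxyphenyl)methanol | COc1cc(OC)c(OC)c(CO)c1OC | intermediate
4 | 3-(bromomethyl)-1,2,4,5-tetramethoxybenzene | COc1cc(OC)c(OC)c(CBr)c1OC | intermediate
5 | 2-methylcyclohex-2-en-1-one | CC1=CCCCC1=O | starting material
6 | dimethylaluminium (S)-2,3-dimethylcyclohex-1-en-1-olate | C[C@H]1CCCC(O[Al](C)C)=C1C | intermediate
7 | lithium trimethylaluminate of the (S)-2,3-dimethylcyclohex-1-en-1-olate | C[C@H]1CCCC(O[Al-](C)(C)C)=C1C.[Li+] | intermediate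
8 | (2R,3S)-2,3-dimethyl-2-(2,3,5,6-tetramethoxybenzyl)cyclohexan-1-one | COc1cc(OC)c(OC)c(C[C@@]2(C)C(=O)CCC[C@@H]2C)c1OC | intermediate
9 | 3-{[(1R,6S)-1,6-dimethyl-2-methylidenecyclohexyl]methyl}-1,2,4,5-tetramethoxybenzene | COc1cc(OC)c(OC)c(C[C@@]2(C)C(=C)CCC[C@@H]2C)c1OC | intermediate
10 | (3R,4S)-3,4-dimethyl-2-methylidene-3-(2,3,5,6-tetramethoxybenzyl)cyclohexan-1-ol (both carbinol epimers) | COc1cc(OC)c(OC)c(C[C@@]2(C)C(=C)C(O)CC[C@@H]2C)c1OC | intermediate
11 | (3R,4S)-3,4-dimethyl-2-methylidene-3-(2,3,5,6-tetramethoxybenzyl)cyclohexan-1-one | COc1cc(OC)c(OC)c(C[C@@]2(C)C(=C)C(=O)CC[C@@H]2C)c1OC | intermediate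
12 | 4-bromo-2-methylbut-1-ene | C=C(C)CCBr | starting material
13 | (3-methylbut-3-en-1-yl)magnesium bromide | C=C(C)CC[Mg]Br | intermediate
14 | {[(3R,4S)-3,4-dimethyl-2-(4-methylpent-4-en-1-yl)-3-(2,3,5,6-tetramethoxybenzyl)cyclohex-1-en-1-yl]oxy}trimethylsilane | COc1cc(OC)c(OC)c(C[C@@]2(C)C(CCCC(C)=C)=C(O[Si](C)(C)C)CC[C@@H]2C)c1OC | intermediate
15 | (2S,3R,4S)-3,4-dimethyl-2-(4-methylpent-4-en-1-yl)-3-(2,3,5,6-tetramethoxybenzyl)cyclohexan-1-one | COc1cc(OC)c(OC)c(C[C@@]2(C)[C@H](CCCC(C)=C)C(=O)CC[C@@H]2C)c1OC | intermediate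
16 | potassium enolate of 15 on the C-6 side | COc1cc(OC)c(OC)c(C[C@@]2(C)[C@H](CCCC(C)=C)C([O-])=CC[C@@H]2C)c1OC.[K+] | intermediate
17 | (4S,5R,6S)-4,5-dimethyl-6-(4-methylpent-4-en-1-yl)-5-(2,3,5,6-tetramethoxybenzyl)cyclohex-1-en-1-yl trifluoromethanesulfonate | COc1cc(OC)c(OC)c(C[C@@]2(C)[C@H](CCCC(C)=C)C(OS(=O)(=O)C(F)(F)F)=CC[C@@H]2C)c1OC | intermediate
18 | neopentyl-type alkylpalladium formate after ring closure (phosphine ligands not drawn; C-4 configuration not specified) | COc1cc(OC)c(OC)c(C[C@@]2(C)[C@@H]3CCCC(C)(C[Pd]OC=O)C3=CC[C@@H]2C)c1OC | intermediate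
19 | 3-{[(1R,2S,8aS)-1,2,5,5-tetramethyl-1,2,3,5,6,7,8,8a-octahydronaphthalen-1-yl]methyl}-1,2,4,5-tetramethoxybenzene | COc1cc(OC)c(OC)c(C[C@@]2(C)[C@@H]3CCCC(C)(C)C3=CC[C@@H]2C)c1OC | intermediate
20 | 2,5-dimethoxy-3-{[(1R,2S,8aS)-1,2,5,5-tetramethyl-1,2,3,5,6,7,8,8a-octahydronaphthalen-1-yl]methyl}cyclohexa-2,5-diene-1,4-dione | COC1=CC(=O)C(OC)=C(C[C@@]2(C)[C@@H]3CCCC(C)(C)C3=CC[C@@H]2C)C1=O | intermediate
21 | 2-hydroxy-5-methoxy-3-{[(1R,2S,8aS)-1,2,5,5-tetramethyl-1,2,3,5,6,7,8,8a-octahydronaphthalen-1-yl]methyl}cyclohexa-2,5-diene-1,4-dione | COC1=CC(=O)C(O)=C(C[C@@]2(C)[C@@H]3CCCC(C)(C)C3=CC[C@@H]2C)C1=O | intermediate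
22 | (S)-2-methylbutan-1-amine | CC[C@H](C)CN | starting material
23 | nakijiquinone J, 2-hydroxy-5-{[(2S)-2-methylbutyl]amino}-3-{[(1R,2S,8aS)-1,2,5,5-tetramethyl-1,2,3,5,6,7,8,8a-octahydronaphthalen-1-yl]methyl}cyclohexa-2,5-diene-1,4-dione | CC[C@H](C)CNC1=CC(=O)C(O)=C(C[C@@]2(C)[C@@H]3CCCC(C)(C)C3=CC[C@@H]2C)C1=O | target

Total step count: 12. Longest linear sequence: 12 steps (1 to 23); compounds 5, 12 and 22 enter at steps 3, 7 and 12.

Steps most likely to fail

Step 9. The alkenylpalladium may be reduced by formate before it inserts, or the neopentyl alkylpalladium may rearrange through 3-exo attack on the ring alkene before hydride capture. The fallback replaces the organopalladium closure by a cationic one and sets out from ketone 15. Condensation with 2,4,6-triisopropylbenzenesulfonyl hydrazide gives the trisylhydrazone F1. A Shapiro reaction (n-BuLi, THF/TMEDA, −78 to 0 °C, deprotonation on the C-6 side) gives the C-5 alkenyllithium F2, which is quenched with Me3SiCl to give the alkenylsilane F3. CF3CO2H in CH2Cl2 at −20 °C should protonate the isopropenyl group to the tertiary C-4 cation; ipso attack of C-5 and loss of the silyl group restore the C-5=C-6 alkene (alkenylsilane-terminated cation–olefin cyclization). The fallback comes back to the route at 19.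

Step 3. C-alkylation of the aluminium-bound enolate may be slow, which allows proton transfer and erodes regio- and diastereocontrol at C-9. The fallback separates the two events and sets out from 5. The same copper-catalysed addition of Me3Al is quenched with Me3SiOTf and Et3N, and the silyl enol ether F4 is isolated. MeLi in THF then liberates the regiodefined lithium enolate F5, which is alkylated with 4 in THF/HMPA at −40 °C. The fallback comes back to the route at 8.

Step 5. The selenium reagent may over-oxidise the alcohol or attack the electron-rich arene and its benzylic CH2. The fallback installs the oxygen before the alkene and sets out from 8. KN(SiMe3)2 gives the potassium enolate F6, which is hydroxylated with 2-(phenylsulfonyl)-3-phenyloxaziridine to the alpha-hydroxy ketone F7. Silylation (t-BuMe2SiOTf, 2,6-lutidine) gives the silyl ether F8, Wittig methylenation (Ph3PCH3Br, KOtBu, toluene, 90 °C) gives the methylidene silyl ether F9, and Bu4NF in THF removes the silyl group. The fallback comes back to the route at 10.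

Further compounds
F1 | step 9 | 2,4,6-triisopropylbenzenesulfonylhydrazone of ketone 15 | COc1cc(OC)c(OC)c(C[C@@]2(C)[C@H](CCCC(C)=C)C(=NNS(=O)(=O)c3c(C(C)C)cc(C(C)C)cc3C(C)C)CC[C@@H]2C)c1OC
F2 | step 9 | C-5 alkenyllithium (lithium in place of the triflate group of 17) | COc1cc(OC)c(OC)c(C[C@@]2(C)[C@H](CCCC(C)=C)C([Li])=CC[C@@H]2C)c1OC
F3 | step 9 | C-5 alkenylsilane (trimethylsilyl in place of the triflate group of 17) | COc1cc(OC)c(OC)c(C[C@@]2(C)[C@H](CCCC(C)=C)C([Si](C)(C)C)=CC[C@@H]2C)c1OC
F4 | step 3 | {[(S)-2,3-dimethylcyclohex-1-en-1-yl]oxy}trimethylsilane | C[C@H]1CCCC(O[Si](C)(C)C)=C1C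
F5 | step 3 | lithium (S)-2,3-dimethylcyclohex-1-en-1-olate | C[C@H]1CCCC(O[Li])=C1C
F6 | step 5 | potassium enolate of ketone 8 | COc1cc(OC)c(OC)c(C[C@@]2(C)C([O-])=CCC[C@@H]2C)c1OC.[K+]
F7 | step 5 | (2R,3S)-6-hydroxy-2,3-dimethyl-2-(2,3,5,6-tetramethoxybenzyl)cyclohexan-1-one (both carbinol epimers) | COc1cc(OC)c(OC)c(C[C@@]2(C)C(=O)C(O)CC[C@@H]2C)c1OC
F8 | step 5 | tert-butyldimethylsilyl ether of F7 | COc1cc(OC)c(OC)c(C[C@@]2(C)C(=O)C(O[Si](C)(C)C(C)(C)C)CC[C@@H]2C)c1OC
F9 | step 5 | tert-butyldimethylsilyl ether of allylic alcohol 10 | COc1cc(OC)c(OC)c(C[C@@]2(C)C(=C)C(O[Si](C)(C)C(C)(C)C)CC[C@@H]2C)c1OC
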